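Target and side product both draw on the same pool, so I compared their rates directly; in that ratio the time step cancels, but the concentrations stay in it.

    intermediate C ⇌ intermediate E (K1 = 0.27, k1 = 0.27 /s)
    intermediate A ⇌ intermediate B (K2 = 12, k2 = 0.18 /s)
    intermediate A ⇌ intermediate C (K3 = 0.19, k3 = 0.044 /s)
    intermediate C → target (k4 = 0.14 /s)
    substrate + intermediate D → side product (k5 = 22 /M/s)
    substrate ⇌ intermediate A (K6 = 36, k6 = 0.082 /s)
    intermediate C ⇌ intermediate D (K7 = 4.3, k7 = 0.89 /s)

| setting | Thursday's | Wednesday's | Friday's |
|---|---|---|---|
| substrate | 2.0 mM | 2.0 mM | 2.0 mM |
| remark | one stirred flow tank at steady state, fed with the mixture as stated, mean residence time 15.0 s | a closed flask charged with all of it at once and left for 5.0 s | a single well-mixed tank run continuously and read at steady state, 5.0 s in it on average |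
| time |  | 5.0 s |  |

- the set-up with the highest share of target in all that became target or side product, at the outlet or at the end ("none" if the first two lie within 2 percentage points) (Thursday's / Wednesday's / Friday's / none)
- share of target in all that became target or side product, at the outlet or at the end, Thursday's
- share of target in all that became target or side product, at the outlet or at the end, Wednesday's
- share of target in all that became target or side product, at the outlet or at the end, Friday's

- percentages count the substrate that a species holds: one side product counts as two
- the stated concentrations are those of everything mixed, before any reaction; amounts are the same in each set-up
- run time (Wednesday's): 5.0 s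

I called that ratio the odds (an instantaneous selectivity): 0.14 /s times c(intermediate C), over doubled 22 /M/s times c(substrate) times c(intermediate D). It is doubled because one side product holds two substrates, and the share is the odds over one plus the odds.

The ladder ran from fast to slow. Intermediate C and intermediate D relaxed into each other with a half-life of 0.632 s, shorter than the 2.52 s of intermediate A with intermediate C. Substrate came last, slower than both, at 8.5 s by its forward step alone. So intermediate C and intermediate D rode on a slow feed, and their ratio was what I needed.

In a tank at steady state, the balance of intermediate D gives c(intermediate D)/c(intermediate C) as 0.89 /s over the sum of the washout rate, the back rate 0.207 /s and 22 /M/s times c(substrate). Neglecting the other substrate terms, I put c(substrate) at 0.897 mM on Thursday's, which made that ratio 3.03, the odds 1.17 and the share 53.9 %. On Friday's, c(substrate) of 1.42 mM made the ratio 2.03, the odds 1.10 and the share 52.4 %.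

In Wednesday's flask, intermediate D starts one step behind intermediate C. I took the early series, with substrate held at its charge and back steps ignored: target grows as the cube of time, side product as the fourth power. Integrated over the run, this gave Wednesday's odds: twice 0.14 /s, over 22 /M/s times the charge times 0.89 /s times the run time, which is 1.43, or a share of 58.8 %. These odds stood higher than either tank's, so I chose Wednesday's.

The forecast also chose Wednesday's, with 54 %, 69.5 % and 52.5 % for Thursday's, Wednesday's and Friday's. Its tank figures lay close to mine, but its flask figure, from “A rough hand integration”, stood above mine.

The simulation gave Wednesday's, with 54.0 % on Thursday's, 66.7 % on Wednesday's and 52.5 % on Friday's. Wednesday's odds came to 2.00, above my 1.43. The neighbouring flask is Wednesday's with 1.2 mM of substrate, read at the same time. The charge stands in the denominator of my odds, so they rise from 1.43 to 2.38, a factor of 1.66. The simulated neighbour gave 76.7 %, which is odds of 3.30, a factor of 1.65 on Wednesday's.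

(The constants used here were chosen freely; the rest is arithmetic.)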